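**Strategy.** Ring A (C1–C5, C10; labdane numbering) is cut across C4–C5 and C2–C3: with C10 left trigonal, C2–C1–C10–C5 is a diene and C3–C4 a dienophile. A catalytic enantioselective Diels–Alder reaction of an acyclic triene chloride with a (Z)-β-silyl methacrolein closes ring A in one operation, forging both bonds, the quaternary C4 beside the C5 methine, and a C3–Si bond as masked hydroxyl. The step exploits this C3/C4 substitution pattern and leaves the C1=C10 alkene, whose epoxide later feeds a titanocene radical cyclization that closes ring B with the exocyclic C8 methylene. Ketone chemistry then installs the 2,3-diol; a nickel coupling adds the butenolide.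

Key step: step 6

Remark (assumption): labdane numbering of the target is used for all atom labels (C17 = exocyclic methylene carbon, C18 = oxygenated carbon on C4, C19 = methyl on C4, C20 = methyl on C10); pent-4-ynal, propyne, benzyldimethylsilane and 4-bromofuran-2(5H)-one are taken as commercial.

**Step 1**
Reactants: 1 pent-4-ynal
Product: 2 (2E)-2-methylhept-2-en-6-ynal
Conditions: 2-(triphenylphosphoranylidene)propanal, toluene, 80 °C
Reagents that add atoms: 2-(triphenylphosphoranylidene)propanal, CC(C=O)=P(c1ccccc1)(c1ccccc1)c1ccccc1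
Why: Wittig olefination with the stabilized ylide should give the (E)-α-methyl enal under thermodynamic control and leaves the terminal alkyne untouched.

**Step 2**
Reactants: 2 (2E)-2-methylhept-2-en-6-ynal
Product: 3 (3E)-3-methylnona-1,3-dien-8-yne
Conditions: Ph3PCH3Br, NaHMDS, THF, 0 °C; then 2, −78 → 0 °C
Reagents that add atoms: methyltriphenylphosphonium bromide, C[P+](c1ccccc1)(c1ccccc1)c1ccccc1.[Br-]
Why: Wittig methylenation of the aldehyde (1,2-addition of the non-stabilized ylide, used without excess base so that the alkyne C–H survives) should give the (E)-1,3-diene with the alkene geometry of 2 retained.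

**Step 3**
Reactants: 3 (3E)-3-methylnona-1,3-dien-8-yne
Product: 6 (3E,7E)-4,8-dimethyldeca-3,7,9-trien-1-ol, via alkenylalane 4 (not isolated), via lithium alanate 5 (not isolated)
Conditions: Me3Al, Cp2ZrCl2 (cat.), CH2Cl2, 0 °C → rt; then n-BuLi, THF, −78 °C; then oxirane, −78 → 0 °C; aq. NH4Cl
Reagents that add atoms: trimethylaluminium, C[Al](C)C; oxirane, C1CO1
Why: Negishi zirconium-catalysed carboalumination adds methyl (internal carbon) and aluminium (terminal carbon) syn across the alkyne, and the derived alanate opens oxirane with retention at the alkenyl carbon, which fixes the (E)-trisubstituted C8=C9 alkene.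

**Step 4**
Reactants: 6 (3E,7E)-4,8-dimethyldeca-3,7,9-trien-1-ol
Product: 7 (3E,7E)-10-chloro-3,7-dimethyldeca-1,3,7-triene
Conditions: PPh3, N-chlorosuccinimide, CH2Cl2, 0 °C → rt
Reagents that add atoms: N-chlorosuccinimide, O=C1CCC(=O)N1Cl
Why: Appel-type chlorination displaces the oxyphosphonium ion of the primary alcohol by chloride (SN2) without touching the diene.

**Step 5**
Reactants: 8 propyne
Product: 9 (2Z)-3-[benzyl(dimethyl)silyl]-2-methylprop-2-enal
Conditions: benzyldimethylsilane, CO (20 atm), Rh4(CO)12 (cat.), Et3N (cat.), toluene, 100 °C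
Reagents that add atoms: benzyldimethylsilane, C[SiH](C)Cc1ccccc1; carbon monoxide, [C-]#[O+]
Why: Rhodium-catalysed silylformylation adds silicon (terminal carbon) and the formyl group (internal carbon) syn across the alkyne, which should give the (Z)-β-silyl enal regio- and stereoselectively.

**Step 6**
Reactants: 7 (3E,7E)-10-chloro-3,7-dimethyldeca-1,3,7-triene; 9 (2Z)-3-[benzyl(dimethyl)silyl]-2-methylprop-2-enal
Product: 11 [(1S,2S,6S)-6-[benzyl(dimethyl)silyl]-2-[(3E)-6-chloro-3-methylhex-3-en-1-yl]-1,3-dimethylcyclohex-3-en-1-yl]methanol, via cycloadduct aldehyde 10 (not isolated)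
Conditions: (S)-3,3-diphenyl-1-(o-tolyl)tetrahydropyrrolo[1,2-c][1,3,2]oxazaborole (20 mol %), Tf2NH (16 mol %), CH2Cl2, −78 → −20 °C; then NaBH4, MeOH, −78 → 0 °C (the antipodal catalyst is used instead should the facial sense demand it)
Reagents that add atoms: none
Why: The aldehyde of 9, bound to the chiral cationic oxazaborolidine, undergoes a concerted but asynchronous normal-demand [4+2] cycloaddition with the s-cis 1,3-diene terminus of 7 (C2=C1–C10=C5), which forms C2–C3 and C4–C5 and thereby closes ring A (the only ring formed, by suprafacial six-centre closure); NaBH4 then reduces the formyl group in the same flask. The closest known reaction type is the oxazaborolidinium-catalysed enantioselective Diels–Alder reaction of 2-substituted acroleins with alkyl-substituted acyclic dienes. Regiochemistry: the electrophilic β-carbon C3 bonds to the unsubstituted terminus C2 and the α-carbon C4 to the alkyl-bearing terminus C5, as dictated by the directing effect of the C5 substituent and by the bulk of silicon on C3, which should outweigh the weaker opposing pull of the C10 methyl. C5 is set by the (E)-geometry of the diene together with the catalyst-controlled face, C4 by the exo orientation of the formyl group (the silyl group cis to it and the bound catalyst turn away from the diene while the small methyl sits endo), and C3 by the (Z)-geometry of 9, this last centre being erased later. The step therefore needs regio-, exo- and facial selectivity, secured by these substituent effects and by the catalyst, and chemoselectivity, which is given because the isolated trisubstituted alkene and the chloride of 7 are inert at low temperature.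

**Step 7**
Reactants: 11 [(1S,2S,6S)-6-[benzyl(dimethyl)silyl]-2-[(3E)-6-chloro-3-methylhex-3-en-1-yl]-1,3-dimethylcyclohex-3-en-1-yl]methanol
Product: 13 (1S,2S,3S)-3-[(3E)-6-chloro-3-methylhex-3-en-1-yl]-2-(hydroxymethyl)-2,4-dimethylcyclohex-4-en-1-ol, via fluorosilane 12 (not isolated)
Conditions: TBAF, THF, 0 °C → rt; then KHCO3, 30% aq. H2O2, MeOH, 40 °C
Reagents that add atoms: hydrogen peroxide, OO
Why: Tamao oxidation: fluoride cleaves the benzyl–silicon bond and the fluorosilane is oxidized by basic peroxide with migration of C3 from silicon to oxygen with retention, under conditions that spare the alkenes and the chloride.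

**Step 8**
Reactants: 13 (1S,2S,3S)-3-[(3E)-6-chloro-3-methylhex-3-en-1-yl]-2-(hydroxymethyl)-2,4-dimethylcyclohex-4-en-1-ol
Product: 14 (1S,2S,3S)-2-{[tert-butyl(dimethyl)silyl]oxymethyl}-3-[(3E)-6-chloro-3-methylhex-3-en-1-yl]-2,4-dimethylcyclohex-4-en-1-ol
Conditions: TBSCl, imidazole, CH2Cl2, 0 °C
Reagents that add atoms: tert-butyldimethylsilyl chloride, CC(C)(C)[Si](C)(C)Cl
Why: Silylation should occur selectively at the primary hydroxyl, the secondary one being flanked by the quaternary C4.

**Step 9**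
Reactants: 14 (1S,2S,3S)-2-{[tert-butyl(dimethyl)silyl]oxymethyl}-3-[(3E)-6-chloro-3-methylhex-3-en-1-yl]-2,4-dimethylcyclohex-4-en-1-ol
Product: 15 (1S,2R,3S,4S,6R)-3-{[tert-butyl(dimethyl)silyl]oxymethyl}-2-[(3E)-6-chloro-3-methylhex-3-en-1-yl]-1,3-dimethyl-7-oxabicyclo[4.1.0]heptan-4-ol (epoxide cis to the hydroxyl)
Conditions: VO(acac)2 (cat.), t-BuOOH, CH2Cl2, rt
Reagents that add atoms: tert-butyl hydroperoxide, CC(C)(C)OO
Why: Vanadium-catalysed hydroxyl-directed epoxidation of the homoallylic alcohol delivers oxygen to the ring alkene (C1=C10) on the face of the hydroxyl and spares the remote trisubstituted alkene; the epoxide configuration is erased later.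

**Step 10**
Reactants: 15 (1S,2R,3S,4S,6R)-3-{[tert-butyl(dimethyl)silyl]oxymethyl}-2-[(3E)-6-chloro-3-methylhex-3-en-1-yl]-1,3-dimethyl-7-oxabicyclo[4.1.0]heptan-4-ol
Product: 16 (1S,2R,3S,6R)-3-{[tert-butyl(dimethyl)silyl]oxymethyl}-2-[(3E)-6-chloro-3-methylhex-3-en-1-yl]-1,3-dimethyl-7-oxabicyclo[4.1.0]heptan-4-one
Conditions: DMP [1,1,1-triacetoxy-1,1-dihydro-1,2-benziodoxol-3(1H)-one], NaHCO3, CH2Cl2, 0 °C → rt
Reagents that add atoms: none
Why: Buffered hypervalent-iodine oxidation of the secondary alcohol should give the β,γ-epoxy ketone under neutral conditions without opening the epoxide.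

**Step 11**
Reactants: 16 (1S,2R,3S,6R)-3-{[tert-butyl(dimethyl)silyl]oxymethyl}-2-[(3E)-6-chloro-3-methylhex-3-en-1-yl]-1,3-dimethyl-7-oxabicyclo[4.1.0]heptan-4-one
Product: 17 (1R,4S,5S,9R,10S)-18-[tert-butyl(dimethyl)silyl]oxy-12-chloro-1-hydroxy-13,14,15,16-tetranorlabd-8(17)-en-3-one
Conditions: Cp2TiCl2, Mn powder (zerovalent manganese), THF, rt, slow addition of 16; aq. NaH2PO4
Reagents that add atoms: none
Why: Cp2TiCl (trivalent titanium, made in the flask) opens the epoxide homolytically to the tertiary C10 radical, which adds 6-endo to the (E)-trisubstituted alkene through a chair transition state (trans ring fusion and equatorial C9 side chain, both set relative to C5), and the tertiary C8 radical is trapped by a second Cp2TiCl and loses hydride toward C17 to give the exocyclic alkene, as in titanocene-mediated epoxypolyene cyclizations.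

**Step 12**
Reactants: 17 (1R,4S,5S,9R,10S)-18-[tert-butyl(dimethyl)silyl]oxy-12-chloro-1-hydroxy-13,14,15,16-tetranorlabd-8(17)-en-3-one
Product: 19 (4S,5S,9R,10S)-18-[tert-butyl(dimethyl)silyl]oxy-12-chloro-13,14,15,16-tetranorlabda-1,8(17)-dien-3-one, via mesylate 18 (not isolated)
Conditions: MsCl, Et3N (excess), CH2Cl2, 0 °C → rt
Reagents that add atoms: none
Why: Mesylation of the β-hydroxy ketone followed by E1cB elimination through the C2 enolate removes the oxygen at C1 and gives the conjugated enone.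

**Step 13**
Reactants: 19 (4S,5S,9R,10S)-18-[tert-butyl(dimethyl)silyl]oxy-12-chloro-13,14,15,16-tetranorlabda-1,8(17)-dien-3-one
Product: 21 (2S,4S,5S,9R,10S)-18-[tert-butyl(dimethyl)silyl]oxy-12-chloro-2-hydroxy-13,14,15,16-tetranorlabd-8(17)-en-3-one, via lithium enolate 20 (not isolated)
Conditions: LiBH(s-Bu)3 (L-Selectride), THF, −78 °C; then 2-(benzenesulfonyl)-3-phenyloxaziridine, −78 → −40 °C; aq. NH4Cl
Reagents that add atoms: 2-(benzenesulfonyl)-3-phenyloxaziridine, O=S(=O)(c1ccccc1)N1OC1c1ccccc1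
Why: Conjugate hydride delivery to the β-unsubstituted enone (the carbonyl is shielded by the quaternary C4) generates the C2–C3 enolate regiospecifically, and oxygen transfer from the oxaziridine occurs on the face opposite to the axial methyl groups on C4 and C10, giving the equatorial 2-hydroxyl.

**Step 14**
Reactants: 21 (2S,4S,5S,9R,10S)-18-[tert-butyl(dimethyl)silyl]oxy-12-chloro-2-hydroxy-13,14,15,16-tetranorlabd-8(17)-en-3-one
Product: 22 (2S,3S,4S,5S,9R,10S)-18-[tert-butyl(dimethyl)silyl]oxy-12-chloro-13,14,15,16-tetranorlabd-8(17)-ene-2,3-diol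
Conditions: NaBH4, MeOH, 0 °C
Reagents that add atoms: none
Why: Hydride should attack the C3 ketone along the axial trajectory (the equatorial approach is blocked by the axial C19 methyl), giving the equatorial 3-hydroxyl trans to the 2-hydroxyl.

**Step 15**
Reactants: 22 (2S,3S,4S,5S,9R,10S)-18-[tert-butyl(dimethyl)silyl]oxy-12-chloro-13,14,15,16-tetranorlabd-8(17)-ene-2,3-diol; 23 4-bromofuran-2(5H)-one
Product: 24 (2S,3S,4S,5S,9R,10S)-18-[tert-butyl(dimethyl)silyl]oxy-2,3-dihydroxylabda-8(17),13-dien-15,16-olide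
Conditions: NiBr2(dme) (10 mol %), 4,4′-di-tert-butyl-2,2′-bipyridine, NaI, Mn powder (zerovalent manganese), DMA, 50 °C
Reagents that add atoms: none
Why: Nickel-catalysed reductive cross-electrophile coupling: the alkenyl bromide adds oxidatively to zerovalent nickel, the primary chloride is activated by in situ iodide exchange and captured as a radical, and reductive elimination forms the C12–C13 bond with tolerance of the free diol and the exocyclic alkene.

**Step 16**
Reactants: 24 (2S,3S,4S,5S,9R,10S)-18-[tert-butyl(dimethyl)silyl]oxy-2,3-dihydroxylabda-8(17),13-dien-15,16-olide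
Product: 25 (2S,3S,4S,5S,9R,10S)-2,3,18-trihydroxylabda-8(17),13-dien-15,16-olide, i.e. 4-{2-[(1R,4aS,5S,6S,7S,8aS)-6,7-dihydroxy-5-(hydroxymethyl)-5,8a-dimethyl-2-methylidenedecahydronaphthalen-1-yl]ethyl}furan-2(5H)-one
Conditions: HF·pyridine, THF, 0 °C → rt
Reagents that add atoms: none
Why: Fluoride-mediated cleavage of the silyl ether frees the C18 hydroxyl under conditions that should neither isomerize the exocyclic alkene nor open the butenolide.

**Compound list**

1 | pent-4-ynal | C#CCCC=O | starting material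
2 | (2E)-2-methylhept-2-en-6-ynal | C#CCC/C=C(\C)C=O | intermediate
3 | (3E)-3-methylnona-1,3-dien-8-yne | C#CCC/C=C(\C)C=C | intermediate
4 | [(1E,5E)-2,6-dimethylocta-1,5,7-trien-1-yl]dimethylaluminium | C[Al](C)/C=C(\C)CC/C=C(\C)C=C | intermediate
5 | lithium butyl[(1E,5E)-2,6-dimethylocta-1,5,7-trien-1-yl]dimethylaluminate | [Li+].CCCC[Al-](C)(C)/C=C(\C)CC/C=C(\C)C=C | intermediate
6 | (3E,7E)-4,8-dimethyldeca-3,7,9-trien-1-ol | OCC/C=C(\C)CC/C=C(\C)C=C | intermediate
7 | (3E,7E)-10-chloro-3,7-dimethyldeca-1,3,7-triene | ClCC/C=C(\C)CC/C=C(\C)C=C | intermediate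
8 | propyne | CC#C | starting material
9 | (2Z)-3-[benzyl(dimethyl)silyl]-2-methylprop-2-enal | O=C/C(C)=C\[Si](C)(C)Cc1ccccc1 | intermediate
10 | (1S,2S,6S)-6-[benzyl(dimethyl)silyl]-2-[(3E)-6-chloro-3-methylhex-3-en-1-yl]-1,3-dimethylcyclohex-3-ene-1-carbaldehyde | ClCC/C=C(\C)CC[C@H]1C(C)=CC[C@H]([Si](C)(C)Cc2ccccc2)[C@]1(C)C=O | intermediate
11 | [(1S,2S,6S)-6-[benzyl(dimethyl)silyl]-2-[(3E)-6-chloro-3-methylhex-3-en-1-yl]-1,3-dimethylcyclohex-3-en-1-yl]methanol | ClCC/C=C(\C)CC[C@H]1C(C)=CC[C@H]([Si](C)(C)Cc2ccccc2)[C@]1(C)CO | intermediate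
12 | [(1S,2S,6S)-2-[(3E)-6-chloro-3-methylhex-3-en-1-yl]-6-[fluoro(dimethyl)silyl]-1,3-dimethylcyclohex-3-en-1-yl]methanol | ClCC/C=C(\C)CC[C@H]1C(C)=CC[C@H]([Si](C)(C)F)[C@]1(C)CO | intermediate
13 | (1S,2S,3S)-3-[(3E)-6-chloro-3-methylhex-3-en-1-yl]-2-(hydroxymethyl)-2,4-dimethylcyclohex-4-en-1-ol | ClCC/C=C(\C)CC[C@H]1C(C)=CC[C@H](O)[C@]1(C)CO | intermediate
14 | (1S,2S,3S)-2-{[tert-butyl(dimethyl)silyl]oxymethyl}-3-[(3E)-6-chloro-3-methylhex-3-en-1-yl]-2,4-dimethylcyclohex-4-en-1-ol | ClCC/C=C(\C)CC[C@H]1C(C)=CC[C@H](O)[C@]1(C)CO[Si](C)(C)C(C)(C)C | intermediate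
15 | (1S,2R,3S,4S,6R)-3-{[tert-butyl(dimethyl)silyl]oxymethyl}-2-[(3E)-6-chloro-3-methylhex-3-en-1-yl]-1,3-dimethyl-7-oxabicyclo[4.1.0]heptan-4-ol | ClCC/C=C(\C)CC[C@H]1[C@]2(C)O[C@@H]2C[C@H](O)[C@]1(C)CO[Si](C)(C)C(C)(C)C | intermediate
16 | (1S,2R,3S,6R)-3-{[tert-butyl(dimethyl)silyl]oxymethyl}-2-[(3E)-6-chloro-3-methylhex-3-en-1-yl]-1,3-dimethyl-7-oxabicyclo[4.1.0]heptan-4-one | ClCC/C=C(\C)CC[C@H]1[C@]2(C)O[C@@H]2CC(=O)[C@]1(C)CO[Si](C)(C)C(C)(C)C | intermediate
17 | (1R,4S,5S,9R,10S)-18-[tert-butyl(dimethyl)silyl]oxy-12-chloro-1-hydroxy-13,14,15,16-tetranorlabd-8(17)-en-3-one | C=C1CC[C@H]2[C@@](C)([C@H](O)CC(=O)[C@]2(C)CO[Si](C)(C)C(C)(C)C)[C@@H]1CCCl | intermediate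
18 | (1R,4S,5S,9R,10S)-18-[tert-butyl(dimethyl)silyl]oxy-12-chloro-3-oxo-13,14,15,16-tetranorlabd-8(17)-en-1-yl methanesulfonate | C=C1CC[C@H]2[C@@](C)([C@H](OS(C)(=O)=O)CC(=O)[C@]2(C)CO[Si](C)(C)C(C)(C)C)[C@@H]1CCCl | intermediate
19 | (4S,5S,9R,10S)-18-[tert-butyl(dimethyl)silyl]oxy-12-chloro-13,14,15,16-tetranorlabda-1,8(17)-dien-3-one | C=C1CC[C@H]2[C@@](C)(C=CC(=O)[C@]2(C)CO[Si](C)(C)C(C)(C)C)[C@@H]1CCCl | intermediate
20 | lithium (4S,5S,9R,10S)-18-[tert-butyl(dimethyl)silyl]oxy-12-chloro-13,14,15,16-tetranorlabda-2,8(17)-dien-3-olate | C=C1CC[C@H]2[C@@](C)(CC=C([O-])[C@]2(C)CO[Si](C)(C)C(C)(C)C)[C@@H]1CCCl.[Li+] | intermediate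
21 | (2S,4S,5S,9R,10S)-18-[tert-butyl(dimethyl)silyl]oxy-12-chloro-2-hydroxy-13,14,15,16-tetranorlabd-8(17)-en-3-one | C=C1CC[C@H]2[C@@](C)(C[C@H](O)C(=O)[C@]2(C)CO[Si](C)(C)C(C)(C)C)[C@@H]1CCCl | intermediate
22 | (2S,3S,4S,5S,9R,10S)-18-[tert-butyl(dimethyl)silyl]oxy-12-chloro-13,14,15,16-tetranorlabd-8(17)-ene-2,3-diol | C=C1CC[C@H]2[C@@](C)(C[C@H](O)[C@@H](O)[C@]2(C)CO[Si](C)(C)C(C)(C)C)[C@@H]1CCCl | intermediate
23 | 4-bromofuran-2(5H)-one | O=C1C=C(Br)CO1 | starting material
24 | (2S,3S,4S,5S,9R,10S)-18-[tert-butyl(dimethyl)silyl]oxy-2,3-dihydroxylabda-8(17),13-dien-15,16-olide | C=C1CC[C@H]2[C@@](C)(C[C@H](O)[C@@H](O)[C@]2(C)CO[Si](C)(C)C(C)(C)C)[C@@H]1CCC1=CC(=O)OC1 | intermediate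
25 | (2S,3S,4S,5S,9R,10S)-2,3,18-trihydroxylabda-8(17),13-dien-15,16-olide | C=C1CC[C@H]2[C@@](C)(C[C@H](O)[C@@H](O)[C@]2(C)CO)[C@@H]1CCC1=CC(=O)OC1 | target

**Step count.** Total: 16 steps. Longest linear sequence: 15 steps (steps 1–4, then 6–16).

**Steps most likely to fail, with fallbacks**

Step 6. The chiral Lewis acid may activate and shield the hindered trisubstituted (Z)-silyl enal insufficiently. Conversion would then be low and regio-, exo- and facial selectivity would erode (bonding of the silyl-bearing carbon to the substituted diene terminus, or formyl-endo approach). The fallback changes both the activation mode and the stereocontrol element to an auxiliary-controlled ionic Diels–Alder reaction. It sets out from 9 (with 7) and comes back at 10. Aldehyde 9 is condensed with anti-pentane-2,4-diol (PPTS, benzene, removal of water) to the chiral dioxane acetal F1, using the diol enantiomer that later delivers (1S,2S,6S)-10. TMSOTf in CH2Cl2 at −78 °C opens F1 to an α,β-unsaturated oxocarbenium ion, a much stronger dienophile whose tethered chiral alkoxide shields one face. Cycloaddition with 7 and re-closure of the acetal should give the cycloadduct acetal F2. Transacetalization (PPTS, wet acetone) releases aldehyde 10, which is reduced as in step 6.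

Step 11. The tertiary C10 radical may be captured by a second trivalent titanium before it cyclizes (reduction or elimination without ring closure), and the β,γ-epoxy ketone may isomerize under the Lewis-acidic conditions. The fallback avoids the epoxide. It sets out from 14 and comes back at 19. Alcohol 14 is oxidized (DMP, NaHCO3) to the β,γ-unsaturated ketone F3. TBSOTf and Et3N convert F3 into the conjugated silyl dienol ether F4. Oxidation of F4 with Cu(OTf)2 and Cu2O in MeCN should generate the dienone radical cation, whose γ-terminus C10 adds to the trisubstituted alkene. Copper-mediated oxidation of the C8 radical then gives the exocyclic alkene and enone 19 directly. This is a vinylogous use of the known copper-mediated oxidative cyclization of unsaturated silyl enol ethers.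

Step 15. Reduction and homocoupling of the bromobutenolide may outrun the slow halide exchange and activation of the primary chloride, so that cross-coupling lags. The fallback builds the butenolide stepwise through a furan. It sets out from 22 and comes back at 24. Halide exchange (NaI, acetone, reflux) gives the iodide F5. Alkylation of excess 3-furyllithium (from 3-bromofuran and n-BuLi, THF, −78 °C; the excess also deprotonates the diol) with F5 gives the 3-alkylfuran F6. Photooxygenation (O2, rose bengal, visible light, i-Pr2NEt, CH2Cl2, −78 °C) should give regioselectively the β-substituted γ-hydroxybutenolide F7. NaBH4 reduces the masked aldehyde of F7 and the hydroxy acid relactonizes to 24.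

**Further compounds**

F1 | step 6 | 2-{(1Z)-1-[benzyl(dimethyl)silyl]prop-1-en-2-yl}-trans-4,6-dimethyl-1,3-dioxane (one enantiomer; the structures of F1 and F2 do not show the hand of the diol) | CC1CC(C)OC(O1)/C(C)=C\[Si](C)(C)Cc1ccccc1
F2 | step 6 | 2-[(1S,2S,6S)-6-[benzyl(dimethyl)silyl]-2-[(3E)-6-chloro-3-methylhex-3-en-1-yl]-1,3-dimethylcyclohex-3-en-1-yl]-trans-4,6-dimethyl-1,3-dioxane | ClCC/C=C(\C)CC[C@H]1C(C)=CC[C@H]([Si](C)(C)Cc2ccccc2)[C@]1(C)C1OC(C)CC(C)O1
F3 | step 11 | (5S,6S)-6-{[tert-butyl(dimethyl)silyl]oxymethyl}-5-[(3E)-6-chloro-3-methylhex-3-en-1-yl]-4,6-dimethylcyclohex-3-en-1-one | ClCC/C=C(\C)CC[C@H]1C(C)=CCC(=O)[C@]1(C)CO[Si](C)(C)C(C)(C)C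
F4 | step 11 | tert-butyl{[(5S,6S)-6-{[tert-butyl(dimethyl)silyl]oxymethyl}-5-[(3E)-6-chloro-3-methylhex-3-en-1-yl]-4,6-dimethylcyclohexa-1,3-dien-1-yl]oxy}dimethylsilane | ClCC/C=C(\C)CC[C@H]1C(C)=CC=C(O[Si](C)(C)C(C)(C)C)[C@]1(C)CO[Si](C)(C)C(C)(C)C
F5 | step 15 | (2S,3S,4S,5S,9R,10S)-18-[tert-butyl(dimethyl)silyl]oxy-12-iodo-13,14,15,16-tetranorlabd-8(17)-ene-2,3-diol | C=C1CC[C@H]2[C@@](C)(C[C@H](O)[C@@H](O)[C@]2(C)CO[Si](C)(C)C(C)(C)C)[C@@H]1CCI
F6 | step 15 | (2S,3S,4S,5S,9R,10S)-18-[tert-butyl(dimethyl)silyl]oxy-15,16-epoxylabda-8(17),13(16),14-triene-2,3-diol | C=C1CC[C@H]2[C@@](C)(C[C@H](O)[C@@H](O)[C@]2(C)CO[Si](C)(C)C(C)(C)C)[C@@H]1CCc1ccoc1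
F7 | step 15 | (2S,3S,4S,5S,9R,10S)-18-[tert-butyl(dimethyl)silyl]oxy-2,3,16-trihydroxylabda-8(17),13-dien-15,16-olide (both C16 epimers) | C=C1CC[C@H]2[C@@](C)(C[C@H](O)[C@@H](O)[C@]2(C)CO[Si](C)(C)C(C)(C)C)[C@@H]1CCC1=CC(=O)OC1O
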